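| setting | alder | ash | birch | flask |
|---|---|---|---|---|
| left-handed substrate | 0.50 M | 0.50 M | 0.50 M | 0.50 M |
| right-handed substrate | 0.50 M | 0.50 M | 0.50 M | 0.50 M |
| reagent | 0.55 M | 2.2 M | 1.1 M | 1.10 M |
| free catalyst | 0.25 mM | 0.25 mM | 0.12 mM | 0.25 mM |
| racemization catalyst | 75 mM | 75 mM | 75 mM | 75 mM |
| remark | run made earlier | run made earlier | run made earlier |  |
| time |  |  |  | 10 d |

- alder (time / d: left-handed product / %, right-handed product / %): 0.500: 1, 0; 1.67: 5, 5; 3.00: 10, 7; 4.00: 11, 8; 6.00: 14, 11
- ash (time / d: left-handed product / %, right-handed product / %): 1.25: 16, 12; 2.50: 32, 20; 4.00: 36, 26; 5.00: 39, 28; 6.00: 39, 31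
- birch (time / d: left-handed product / %, right-handed product / %): 1.25: 6, 4; 2.50: 11, 5; 4.00: 11, 10; 5.00: 16, 8; 6.00: 16, 9

(readings scatter by 1.5 percentage points)

- free catalyst is single-handed; left-handed substrate and right-handed substrate are mirror images of each other, charged as a racemate, each of them at the stated concentration
- the analysis behind the earlier runs scatters by 1.5 percentage points, standard deviation
- an excess is below zero if the other one leads

* left-handed product and right-handed product together, in percent of the left-handed substrate and right-handed substrate charged together, at 10 d
* excess of left-handed product over right-handed product in the product at 10 d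
* whether the exchange between left-handed substrate and right-handed substrate keeps pace with the reaction: how far the product's excess at 10 d gets from its value without exchange to its value with instant exchange (above 80% keeps pace, below 20% hardly takes part, else lags behind)

- Litres per mole per day is the unit to reckon in. With the main step alone, summed product grows as k·c(reagent)·c(substrates), and k in that unit holds for one charge of free catalyst, here 0.25 mM.
- Integrating with both concentrations falling, the ash reading at 4.00 d, summed product 0.620 M, gives 0.133 L mol⁻¹ d⁻¹, the second-order constant read at that catalyst charge.
- The alder reading at 6.00 d, with a quarter of the ash reagent and summed product 0.250 M, gives 0.118 L mol⁻¹ d⁻¹, so the form survives a large change of reagent.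
- For the flask, with 1.10 M of reagent at 10 d, this reckoning of my own gives 60.9%.
- Adding handedness opens an excess. The first two ash readings pooled show 20.0%, and the ash reading at 4.00 d, near the conversion expected here, shows 16.1%.
- Adding exchange, my reckoning gives the flask 10 d for a conversion close to that of the ash reading at 4.00 d. With the same charge of racemization catalyst, exchange therefore has longer to act in the flask, and my excess lies between those two readings.
- The forecast gives 52% (45% to 59%), an excess of 17% (12% to 23%) and "lags behind", holding that “Exchange therefore seems slow but not absent”. My sum stands above its range.
- The flask gives 60.3%, an excess of 17.4%, and lags behind, at 30% of the way to instant exchange.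

    reagent + free catalyst + left-handed substrate → free catalyst + left-handed product (k = 52.0 L² mol⁻² h⁻¹)
    reagent + free catalyst + right-handed substrate → free catalyst + right-handed product (k = 32.0 L² mol⁻² h⁻¹)
    left-handed substrate + racemization catalyst ⇌ right-handed substrate + racemization catalyst, rate k3*[racemization catalyst]*[left-handed substrate] forward; the back reaction follows from the equilibrium constant (k = 0.120 L mol⁻¹ h⁻¹)
    racemization catalyst → spent catalyst (k = 0.0140 h⁻¹)
    reagent ⇌ dormant form (K = 0.910, k = 0.460 h⁻¹)

- In the flask at 10.0 d, left-handed substrate goes to left-handed product 11 times as fast as to right-handed substrate, counting the forward exchange alone. Racemization catalyst in the flask then stands at 3.47% of its charge.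
- A neighbour charged with 0.28 M of reagent has less reagent than the two substrates together, so reagent is the limiting reagent, with a ceiling of 28.0% of the substrates charged. The same k gives 19.3%, and the computed neighbour gives 19.2%, with an excess of 22.2%.

The data are simulated from invented constants; scatter was added.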